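**Plan**

1. Numbering (cembrane): macrocycle C1–C14; C15 = CMe2–O on C1, joined through oxygen to C3; C18 = CH2O on C4; C19 = formyl carbon on C8; C20 = methyl on C12.
2. Cuts, in retrosynthetic order: malonyl C–O at C18; C9–C10 (14-membered ring, sulfone carbanion onto a Morita–Baylis–Hillman acetate); C7–C8 (acrylate); C12–C13 (alkyl–alkenyl coupling with a C10–C12/C20 unit from but-2-yn-1-ol); C5–C6 and C13–C14 (two Wittig reactions); then the C5 carboxyl and C14 formyl carbons are rejoined (C5–C14) to a cyclohexanone and the C18 oxygen is removed.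
3. Enabling feature: the oxolane (O, C15, C1, C2, C3) carries C4 on C3 and C14 on C1 cis to each other, so with C5 as a ketone between C4 and C14 it is a 6-oxabicyclo[3.2.1]octan-3-one whose ether oxygen is β to the carbonyl. Cutting O–C3 (retro-oxa-Michael) gives the enone of hydrated (S)-carvone, whose ten carbons are C1–C5, C14, C15–C17 and C18.
4. Forward: the oxolane closes first inside the bicycle, C18 is oxygenated through the exocyclic enone, the carbocycle is opened at C5–C14 by ozonolysis of the kinetic silyl enol ether, both arms are extended, and the macrocycle closes last at C9–C10.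
5. Stereochemistry: C1 from (S)-carvone; C3 from the only possible (cis) bridging; C4 from equilibration to the equatorial epimer (step 2 and again, after C18 oxygenation, step 5); 11Z from trans-hydroalumination–iodination and a stereoretentive coupling; 7E from the addition–elimination.

Key step: step 2

Remark on the chemistry: C7 of 25 and 26 and C10 of 27 and 28 should form as mixtures of epimers and are left undefined in the SMILES, because both centres lose their stereogenicity before the target is reached.

**Route**

Step 1
Reactants: 1 (S)-carvone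
Product: 2 (S)-8-hydroxycarvotanacetone
Conditions: 50% aq. H2SO4, 0 °C → rt
Reagents that add atoms: water, O
Why: Acid-catalysed Markovnikov hydration of the 1,1-disubstituted isopropenyl alkene through its tertiary cation should be much faster at low temperature than any reaction of the protonated enone, and the C1 stereocentre is not involved.

Step 2
Reactants: 2 (S)-8-hydroxycarvotanacetone
Product: 3 (1S,4R,5R)-4,7,7-trimethyl-6-oxabicyclo[3.2.1]octan-3-one
Conditions: KOtBu (0.2 equiv), tBuOH/THF, 0 °C → rt; AcOH quench
Reagents that add atoms: none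
Why: Catalytic tert-butoxide deprotonates the tertiary C15 hydroxyl, the alkoxide adds to the enone β-carbon C3, and the C4=C5 enolate is protonated by tert-butanol, which regenerates the base; this is an intramolecular oxa-Michael addition of the kind by which hydroxy enones give bridged bicyclic ethers of the pinol type. The oxolane (O, C15, C1, C2, C3) closes in a 5-exo-trig mode. The side chain on C1 can reach C3 only from its own face and only when axial, so the new ring can only be cis-fused across C1 and C3, and C3 is fixed by the C1 centre taken from (S)-carvone. C4 is set on protonation and, because addition and enolisation are both reversible here, it should settle in the epimer with the methyl equatorial on the chair cyclohexanone and cis to the ether oxygen, the hydrogen being axial and anti to the C3–O bond. The step needs the closed ketone to be favoured over the open enone and O–C3 closure to beat intermolecular alkoxide addition, and it relies for this on the 1,3-relationship of C1 and C3 on a six-membered ring, on a hindered non-nucleophilic base and on a protic medium that keeps the enolate concentration low.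

Step 3
Reactants: 3 (1S,4R,5R)-4,7,7-trimethyl-6-oxabicyclo[3.2.1]octan-3-one
Product: 4 C4=C5 trimethylsilyl enol ether of 3
Conditions: Me3SiCl, NaI, Et3N, MeCN, rt
Reagents that add atoms: chlorotrimethylsilane, C[Si](C)(C)Cl
Why: Silylation under equilibrating conditions with Me3SiI formed in the flask favours the more substituted enol ether of 2-alkylcyclohexanones, here the C4=C5 isomer, since neither enol double bond lies at a bridgehead (thermodynamic silyl enol ether formation).

Step 4
Reactants: 4 C4=C5 trimethylsilyl enol ether of 3
Product: 6 (1S,5R)-7,7-dimethyl-4-methylidene-6-oxabicyclo[3.2.1]octan-3-one, via 4-phenylselanyl ketone 5 (not isolated)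
Conditions: PhSeCl, CH2Cl2, −78 °C; then 30% aq. H2O2, pyridine, 0 °C → rt
Reagents that add atoms: none
Why: Electrophilic selenenylation of the silyl enol ether places PhSe on C4, and the selenoxide formed on oxidation undergoes syn-elimination that can only take a methyl hydrogen, because elimination towards C3 would give a bridgehead alkene, so the exocyclic enone is the only possible product (selenoxide elimination).

Step 5
Reactants: 6 (1S,5R)-7,7-dimethyl-4-methylidene-6-oxabicyclo[3.2.1]octan-3-one
Product: 7 (1S,4R,5R)-4-[(4-methoxybenzyloxy)methyl]-7,7-dimethyl-6-oxabicyclo[3.2.1]octan-3-one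
Conditions: 4-MeOC6H4CH2OH (3 equiv), KOtBu (0.1 equiv), THF, 0 °C; AcOH quench
Reagents that add atoms: 4-methoxybenzyl alcohol, COc1ccc(CO)cc1
Why: Base-catalysed oxa-Michael addition of the primary alkoxide to the unhindered methylene terminus is reversible and is followed by equilibrating protonation at C4, so that the C18 arm should again take the equatorial position cis to the ether oxygen for the same reason as the methyl group of 3.

Step 6
Reactants: 7 (1S,4R,5R)-4-[(4-methoxybenzyloxy)methyl]-7,7-dimethyl-6-oxabicyclo[3.2.1]octan-3-one
Product: 8 C5=C14 trimethylsilyl enol ether of 7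
Conditions: Me3SiCl, LiN(iPr)2 (added last), THF, −78 °C
Reagents that add atoms: chlorotrimethylsilane, C[Si](C)(C)Cl
Why: Kinetic deprotonation by the hindered amide takes the methylene C14 over the methine C4, and trapping in the flask prevents equilibration to the C4 enolate, which could expel either β-alkoxy group (regioselective kinetic silyl enol ether formation).

Step 7
Reactants: 8 C5=C14 trimethylsilyl enol ether of 7
Product: 10 methyl ester with C14 aldehyde, via aldehyde acid 9 (not isolated)
Conditions: O3, CH2Cl2/MeOH, −78 °C (Sudan red 7B end point); Me2S, −78 °C → rt; then Me3SiCHN2, toluene/MeOH, 0 °C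
Reagents that add atoms: ozone, [O-][O+]=O; trimethylsilyldiazomethane, C[Si](C)(C)C=[N+]=[N-]
Why: The electron-rich enol ether double bond is cleaved by ozone far faster than the anisyl ring is attacked when the gas stream is stopped at the indicator end point, giving the C5 acid and the C14 aldehyde, and the acid is then methylated under neutral conditions that leave the aldehyde and both α-stereocentres untouched (ozonolysis of a silyl enol ether, then diazoalkane esterification).

Step 8
Reactants: 10 methyl ester with C14 aldehyde
Product: 11 vinyl ester (C13=C14 alkene)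
Conditions: Ph3PCH3Br, KN(SiMe3)2, THF, 0 °C; then 10, −78 → 0 °C
Reagents that add atoms: methyltriphenylphosphonium bromide, C[P+](c1ccccc1)(c1ccccc1)c1ccccc1.[Br-]
Why: Wittig methylenation of the aldehyde is faster at low temperature than ylide attack on the ester or enolisation at C1, whose cis relationship to the C3 side chain is in any case the more stable arrangement on the oxolane.

Step 9
Reactants: 11 vinyl ester (C13=C14 alkene)
Product: 12 C5 primary alcohol
Conditions: LiAlH4, THF, 0 °C
Reagents that add atoms: none
Why: Hydride reduction of the methyl ester to the primary alcohol is uneventful next to a terminal alkene, a benzyl-type ether and an oxolane, and it removes the acidity of the C4 hydrogen (LiAlH4 ester reduction).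

Step 10
Reactants: 12 C5 primary alcohol
Product: 14 (E)-enoate (C5=C6), via C5 aldehyde 13 (not isolated)
Conditions: Dess–Martin periodinane, NaHCO3, CH2Cl2, 0 °C → rt; then Ph3P=CHCO2Me, rt
Reagents that add atoms: methyl (triphenylphosphoranylidene)acetate, COC(=O)C=P(c1ccccc1)(c1ccccc1)c1ccccc1
Why: Buffered periodinane oxidation followed by immediate trapping with the stabilised ylide avoids isolating the α-branched aldehyde with two β-alkoxy groups, which could epimerise or eliminate, and the stabilised Wittig reaction gives the (E)-enoate (one-pot Dess–Martin oxidation and Wittig olefination).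

Step 11
Reactants: 14 (E)-enoate (C5=C6)
Product: 15 saturated C7 methyl ester
Conditions: Mg turnings, MeOH, 0 °C → rt
Reagents that add atoms: none
Why: Magnesium in methanol reduces the conjugated enoate by electron transfer while the isolated vinyl group, the 4-methoxybenzyl ether and the oxolane are inert, and no leaving group sits on C4 to be expelled (Mg/MeOH conjugate reduction).

Step 12
Reactants: 16 but-2-yn-1-ol
Product: 18 (Z)-3-iodobut-2-en-1-ol, via cyclic alkenylalanate 17 (not isolated)
Conditions: NaAlH2(OCH2CH2OMe)2, THF, 0 °C → rt; then I2, THF, −78 → 0 °C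
Reagents that add atoms: iodine, II
Why: Alkoxide-directed trans-hydroalumination delivers hydride to the carbon next to CH2O and aluminium to the methyl-bearing carbon within a five-membered alanate, and iodine replaces aluminium with retention, so that iodine and CH2OH end up cis as the later 11Z geometry demands (hydroalumination–iodination of a propargylic alcohol).

Step 13
Reactants: 15 saturated C7 methyl ester; 18 (Z)-3-iodobut-2-en-1-ol
Product: 20 (11Z)-allylic alcohol with C12–C13 bond, via B-alkyl-9-BBN 19 (not isolated)
Conditions: 9-BBN-H, THF, 0 °C → rt; then 18, Pd(dppf)Cl2 (cat.), AsPh3, aq. Cs2CO3, DMF, rt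
Reagents that add atoms: none
Why: 9-BBN adds to the terminal alkene with boron on C13 without touching the ester, and the B-alkyl Suzuki–Miyaura coupling with the alkenyl iodide proceeds with retention of alkene geometry and tolerates the free hydroxyl, forming C12–C13 and the 11Z trisubstituted alkene.

Step 14
Reactants: 20 (11Z)-allylic alcohol with C12–C13 bond
Product: 21 (11Z)-allylic bromide
Conditions: CBr4, PPh3, CH2Cl2, 0 °C
Reagents that add atoms: tetrabromomethane, BrC(Br)(Br)Br
Why: The Appel reaction converts the primary allylic alcohol into the bromide by SN2 attack of bromide on the alkoxyphosphonium ion at low temperature, without allylic transposition or loss of the Z geometry.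

Step 15
Reactants: 21 (11Z)-allylic bromide
Product: 22 (11Z)-allylic phenyl sulfone
Conditions: PhSO2Na, DMF, rt
Reagents that add atoms: sodium benzenesulfinate, [Na+].[O-]S(=O)c1ccccc1
Why: Sulfinate displaces the primary allylic bromide through sulfur by SN2 in a dipolar aprotic solvent to give the allylic sulfone with the alkene position and geometry unchanged (sulfinate alkylation).

Step 16
Reactants: 22 (11Z)-allylic phenyl sulfone
Product: 23 C7 aldehyde
Conditions: iBu2AlH (1.1 equiv), CH2Cl2, −78 °C; aq. potassium sodium tartrate
Reagents that add atoms: none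
Why: At −78 °C the aluminium hemiacetal formed from the methyl ester and one equivalent of iBu2AlH survives until work-up, so the C7 aldehyde is released without over-reduction while the sulfone and ethers are inert (partial ester reduction).

Step 17
Reactants: 23 C7 aldehyde; 24 methyl acrylate
Product: 25 Morita–Baylis–Hillman alcohol (C7 epimers)
Conditions: methyl acrylate (excess), DABCO (1 equiv), 1,4-dioxane/H2O (1:1), rt
Reagents that add atoms: none
Why: DABCO adds to methyl acrylate and the resulting enolate adds to the unhindered aliphatic aldehyde, forming C7–C8 in a Morita–Baylis–Hillman reaction in which no other group of 23 takes part, and the new C7 carbinol centre forms as a mixture of epimers that does not matter because this carbon becomes sp2.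

Step 18
Reactants: 25 Morita–Baylis–Hillman alcohol (C7 epimers)
Product: 26 Morita–Baylis–Hillman acetate (C7 epimers)
Conditions: Ac2O, pyridine, DMAP (cat.), CH2Cl2, 0 °C
Reagents that add atoms: acetic anhydride, CC(=O)OC(C)=O
Why: Acylation of the secondary allylic alcohol under nucleophilic catalysis at low temperature gives the acetate before allylic transposition can set in (DMAP-catalysed acetylation).

Step 19
Reactants: 26 Morita–Baylis–Hillman acetate (C7 epimers)
Product: 27 macrocyclic (7E,11Z)-enoate with C10 sulfone (C10 epimers)
Conditions: NaN(SiMe3)2 (1.1 equiv) added slowly to 26 in THF (0.002 M), −78 → −20 °C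
Reagents that add atoms: none
Why: The amide base deprotonates only the allylic sulfone, whose carbanion adds through its α-carbon C10 to the acrylate terminus C9, and the ester enolate then expels acetate from C7 in an SN2′ addition–elimination of the kind known for Morita–Baylis–Hillman acetates of acrylates, which places C6 cis to C9 and trans to the ester (7E), while high dilution favours the 14-membered ring over oligomers.

Step 20
Reactants: 27 macrocyclic (7E,11Z)-enoate with C10 sulfone (C10 epimers)
Product: 28 macrocyclic C19 allylic alcohol with C10 sulfone (C10 epimers)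
Conditions: iBu2AlH (3 equiv), CH2Cl2, −78 °C
Reagents that add atoms: none
Why: iBu2AlH reduces the conjugated ester by 1,2-addition to the allylic alcohol without touching the alkene geometry or the sulfone, which removes the only group that the hydride of the next step would attack (1,2-reduction of an enoate).

Step 21
Reactants: 28 macrocyclic C19 allylic alcohol with C10 sulfone (C10 epimers)
Product: 29 macrocyclic (7E,11Z)-dienyl C19 alcohol
Conditions: PdCl2(dppp) (cat.), LiBHEt3 (3 equiv), THF, 0 °C → rt
Reagents that add atoms: none
Why: Zerovalent palladium ionises the allylic sulfone to a π-allyl complex and hydride from LiBHEt3 is delivered to the less substituted terminus C10, a desulfonylation known to keep the position and geometry of trisubstituted alkenes with the dppp ligand, while the alkoxide of the C19 alcohol is no leaving group (palladium-catalysed reductive desulfonylation).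

Step 22
Reactants: 29 macrocyclic (7E,11Z)-dienyl C19 alcohol
Product: 30 macrocyclic (7E)-enal with C18 4-methoxybenzyl ether
Conditions: MnO2, CH2Cl2, rt
Reagents that add atoms: none
Why: MnO2 oxidises only allylic alcohols and should give the enal with the 7E geometry intact, since the aldehyde stays trans to C6, which is the more stable arrangement (allylic oxidation).

Step 23
Reactants: 30 macrocyclic (7E)-enal with C18 4-methoxybenzyl ether
Product: 31 macrocyclic enal with free C18 alcohol
Conditions: DDQ, CH2Cl2/pH 7 buffer, 0 °C
Reagents that add atoms: none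
Why: DDQ removes the electron-rich 4-methoxybenzyl ether by benzylic hydride abstraction and hydrolysis of the oxocarbenium ion under buffered conditions that the enal, the trisubstituted alkene and the oxolane tolerate (oxidative cleavage of a 4-methoxybenzyl ether).

Step 24
Reactants: 31 macrocyclic enal with free C18 alcohol
Product: 32 CNP0170412.1
Conditions: Meldrum's acid (1.5 equiv), toluene, 90 °C
Reagents that add atoms: Meldrum's acid, CC1(C)OC(=O)CC(=O)O1
Why: On heating, the primary alcohol opens Meldrum's acid at an acyl carbon and the adduct loses acetone to leave the malonic half ester directly, and without an amine catalyst no Knoevenagel condensation with the hindered α-substituted enal is expected (alcoholysis of Meldrum's acid).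

**Compound list**

1 | (S)-carvone, (5S)-2-methyl-5-(prop-1-en-2-yl)cyclohex-2-en-1-one | CC1=CC[C@@H](CC1=O)C(C)=C | starting material
2 | (S)-8-hydroxycarvotanacetone, (5S)-5-(2-hydroxypropan-2-yl)-2-methylcyclohex-2-en-1-one | CC1=CC[C@@H](CC1=O)C(C)(C)O | intermediate
3 | (1S,4R,5R)-4,7,7-trimethyl-6-oxabicyclo[3.2.1]octan-3-one (methyl equatorial, cis to the ether oxygen) | O=C1[C@H](C)[C@H]2C[C@@H](C1)C(C)(C)O2 | intermediate
4 | (1S,5R)-4,7,7-trimethyl-3-(trimethylsilyloxy)-6-oxabicyclo[3.2.1]oct-3-ene (C4=C5 enol ether) | C[Si](C)(C)OC1=C(C)[C@H]2C[C@@H](C1)C(C)(C)O2 | intermediate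
5 | 4,7,7-trimethyl-4-(phenylselanyl)-6-oxabicyclo[3.2.1]octan-3-one (bridgeheads as in 3; C4 configuration of no consequence) | O=C1C(C)([Se]c3ccccc3)[C@H]2C[C@@H](C1)C(C)(C)O2 | intermediate (not isolated)
6 | (1S,5R)-7,7-dimethyl-4-methylidene-6-oxabicyclo[3.2.1]octan-3-one | O=C1C(=C)[C@H]2C[C@@H](C1)C(C)(C)O2 | intermediate
7 | (1S,4R,5R)-4-[(4-methoxybenzyloxy)methyl]-7,7-dimethyl-6-oxabicyclo[3.2.1]octan-3-one (C18 arm equatorial, cis to the ether oxygen) | O=C1[C@H](COCc3ccc(OC)cc3)[C@H]2C[C@@H](C1)C(C)(C)O2 | intermediate
8 | (1S,4R,5R)-4-[(4-methoxybenzyloxy)methyl]-7,7-dimethyl-3-(trimethylsilyloxy)-6-oxabicyclo[3.2.1]oct-2-ene (C5=C14 enol ether) | C1=C(O[Si](C)(C)C)[C@H](COCc3ccc(OC)cc3)[C@H]2C[C@@H]1C(C)(C)O2 | intermediate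
9 | 2-(cis-4-formyl-5,5-dimethyloxolan-2-yl)-3-(4-methoxybenzyloxy)propanoic acid (C5 acid, C14 aldehyde; C1, C3, C4 as in 7) | OC(=O)[C@H](COCc1ccc(OC)cc1)[C@H]2C[C@@H](C=O)C(C)(C)O2 | intermediate (not isolated)
10 | methyl 2-(cis-4-formyl-5,5-dimethyloxolan-2-yl)-3-(4-methoxybenzyloxy)propanoate | COC(=O)[C@H](COCc1ccc(OC)cc1)[C@H]2C[C@@H](C=O)C(C)(C)O2 | intermediate
11 | methyl 2-(cis-4-ethenyl-5,5-dimethyloxolan-2-yl)-3-(4-methoxybenzyloxy)propanoate | COC(=O)[C@H](COCc1ccc(OC)cc1)[C@H]2C[C@@H](C=C)C(C)(C)O2 | intermediate
12 | 2-(cis-4-ethenyl-5,5-dimethyloxolan-2-yl)-3-(4-methoxybenzyloxy)propan-1-ol | OC[C@H](COCc1ccc(OC)cc1)[C@H]2C[C@@H](C=C)C(C)(C)O2 | intermediate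
13 | 2-(cis-4-ethenyl-5,5-dimethyloxolan-2-yl)-3-(4-methoxybenzyloxy)propanal | O=C[C@H](COCc1ccc(OC)cc1)[C@H]2C[C@@H](C=C)C(C)(C)O2 | intermediate (not isolated)
14 | methyl (2E)-4-(cis-4-ethenyl-5,5-dimethyloxolan-2-yl)-5-(4-methoxybenzyloxy)pent-2-enoate | COC(=O)/C=C/[C@H](COCc1ccc(OC)cc1)[C@H]2C[C@@H](C=C)C(C)(C)O2 | intermediate
15 | methyl 4-(cis-4-ethenyl-5,5-dimethyloxolan-2-yl)-5-(4-methoxybenzyloxy)pentanoate | COC(=O)CC[C@H](COCc1ccc(OC)cc1)[C@H]2C[C@@H](C=C)C(C)(C)O2 | intermediate
16 | but-2-yn-1-ol | CC#CCO | starting material
17 | sodium 2,2-bis(2-methoxyethoxy)-3-methyl-1-oxa-2-aluminacyclopent-3-ene-2-uide (cyclic alkenylalanate) | CC1=CCO[Al-]1(OCCOC)OCCOC.[Na+] | intermediate (not isolated)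
18 | (Z)-3-iodobut-2-en-1-ol | C/C(I)=C/CO | intermediate
19 | B-alkyl-9-BBN adduct of 15 (boron on C13) | COC(=O)CC[C@H](COCc1ccc(OC)cc1)[C@H]2C[C@@H](CCB3C4CCCC3CCC4)C(C)(C)O2 | intermediate (not isolated)
20 | methyl 4-{cis-4-[(3Z)-5-hydroxy-3-methylpent-3-en-1-yl]-5,5-dimethyloxolan-2-yl}-5-(4-methoxybenzyloxy)pentanoate | COC(=O)CC[C@H](COCc1ccc(OC)cc1)[C@H]2C[C@@H](CC/C(C)=C\CO)C(C)(C)O2 | intermediate
21 | methyl 4-{cis-4-[(3Z)-5-bromo-3-methylpent-3-en-1-yl]-5,5-dimethyloxolan-2-yl}-5-(4-methoxybenzyloxy)pentanoate | COC(=O)CC[C@H](COCc1ccc(OC)cc1)[C@H]2C[C@@H](CC/C(C)=C\CBr)C(C)(C)O2 | intermediate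
22 | methyl 4-{cis-5,5-dimethyl-4-[(3Z)-3-methyl-5-(phenylsulfonyl)pent-3-en-1-yl]oxolan-2-yl}-5-(4-methoxybenzyloxy)pentanoate | COC(=O)CC[C@H](COCc1ccc(OC)cc1)[C@H]2C[C@@H](CC/C(C)=C\CS(=O)(=O)c3ccccc3)C(C)(C)O2 | intermediate
23 | 4-{cis-5,5-dimethyl-4-[(3Z)-3-methyl-5-(phenylsulfonyl)pent-3-en-1-yl]oxolan-2-yl}-5-(4-methoxybenzyloxy)pentanal | O=CCC[C@H](COCc1ccc(OC)cc1)[C@H]2C[C@@H](CC/C(C)=C\CS(=O)(=O)c3ccccc3)C(C)(C)O2 | intermediate
24 | methyl acrylate | C=CC(=O)OC | starting material
25 | methyl 3-hydroxy-7-(4-methoxybenzyloxy)-2-methylidene-6-{cis-5,5-dimethyl-4-[(3Z)-3-methyl-5-(phenylsulfonyl)pent-3-en-1-yl]oxolan-2-yl}heptanoate (C3 of the heptanoate = C7, both epimers) | COC(=O)C(=C)C(O)CC[C@H](COCc1ccc(OC)cc1)[C@H]2C[C@@H](CC/C(C)=C\CS(=O)(=O)c3ccccc3)C(C)(C)O2 | intermediate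
26 | 3-O-acetate of 25 (both C7 epimers) | COC(=O)C(=C)C(OC(C)=O)CC[C@H](COCc1ccc(OC)cc1)[C@H]2C[C@@H](CC/C(C)=C\CS(=O)(=O)c3ccccc3)C(C)(C)O2 | intermediate
27 | macrocycle: (7E,11Z)-cembra-7,11-diene with 3,15-ether bridge, C19 methyl ester on C8, phenylsulfonyl on C10 (both epimers), 4-methoxybenzyloxy on C18; C1, C3, C4 as in the target | C/C1=C/C(S(=O)(=O)c3ccccc3)C/C(C(=O)OC)=C\CC[C@H](COCc3ccc(OC)cc3)[C@H]2C[C@@H](CC1)C(C)(C)O2 | intermediate
28 | as 27 with CH2OH (C19) on C8 in place of the ester (both C10 epimers) | C/C1=C/C(S(=O)(=O)c3ccccc3)C/C(CO)=C\CC[C@H](COCc3ccc(OC)cc3)[C@H]2C[C@@H](CC1)C(C)(C)O2 | intermediate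
29 | (7E,11Z)-3,15-epoxy-18-(4-methoxybenzyloxy)cembra-7,11-dien-19-ol (C10 = CH2) | C/C1=C/CC/C(CO)=C\CC[C@H](COCc3ccc(OC)cc3)[C@H]2C[C@@H](CC1)C(C)(C)O2 | intermediate
30 | (7E,11Z)-3,15-epoxy-18-(4-methoxybenzyloxy)cembra-7,11-dien-19-al | C/C1=C/CC/C(C=O)=C\CC[C@H](COCc3ccc(OC)cc3)[C@H]2C[C@@H](CC1)C(C)(C)O2 | intermediate
31 | (7E,11Z)-3,15-epoxy-18-hydroxycembra-7,11-dien-19-al | C/C1=C/CC/C(C=O)=C\CC[C@H](CO)[C@H]2C[C@@H](CC1)C(C)(C)O2 | intermediate
32 | CNP0170412.1, hydrogen malonate (at O18) of 31; C1 R, C3 R, C4 R, 7E, 11Z in cembrane numbering | C/C1=C/CC/C(C=O)=C\CC[C@H](COC(=O)CC(=O)O)[C@H]2C[C@@H](CC1)C(C)(C)O2 | target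

**Count**

Total steps: 24. Longest linear sequence: 23 steps (steps 1–11 and 13–24, from (S)-carvone); step 12 is a one-step branch.

**Three steps most likely to fail**

1. Step 19. The ring closure may be outrun by intermolecular addition leading to oligomers, by attack through the γ-carbon C12 of the allyl sulfone anion, or by base-induced loss of the acetate. The fallback sets out from 25 and returns at 27. N-Bromosuccinimide/Me2S in CH2Cl2 at 0 °C converts the allylic alcohol with transposition into the rearranged primary allylic bromide, the (2Z)-2-(bromomethyl)hept-2-enoate F1, in which the C7=C8 alkene is already in place with C6 cis to C9. Deprotonation of the sulfone (NaN(SiMe3)2, THF, high dilution, −78 °C) then closes the ring by direct SN2 alkylation at the primary allylic carbon C9, the sulfone/allylic halide closure long used for 14-membered carbocycles, and gives 27.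

2. Step 5. The alkoxide addition is an equilibrium that runs through the same enolate as the retro-oxa-Michael ring opening, and the exocyclic enone may dimerise or polymerise before it is trapped. The fallback sets out from 6 and returns at 7 without any equilibrating base. Conjugate borylation with bis(pinacolato)diboron, catalysed by CuCl/NaOtBu/bis(2-diphenylphosphinophenyl) ether in THF/MeOH, should give the β-boryl ketone F2; protonation of the enolate at C4 from the face opposite the ether bridge leads to the same equatorial C18 arm. NaBO3·4H2O in THF/H2O oxidises the C–B bond to the β-hydroxy ketone F3, and 4-methoxybenzyl 2,2,2-trichloroacetimidate with catalytic camphorsulfonic acid in CH2Cl2 gives 7.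

3. Step 2. Under catalytic base the closed ketone and the open hydroxy enone interconvert, and the position of this equilibrium may leave much of 2 unchanged. The fallback sets out from 2 and returns at 4. KN(SiMe3)2 (1.1 equiv) in THF at −78 → 0 °C turns the tertiary alkoxide, by the same O–C3 closure, into the far less basic C4=C5 enolate of the bicycle, which should pull the anionic equilibrium to the closed side whatever the neutral one does. Me3SiCl then traps the enolate on oxygen as 4 itself, so no compound outside the route is made (none, F0). C4 is then set in step 5 only, which in that case is best run by the base-free borylation detour described under point 2.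

**Further compounds**

F1 | step 19 | methyl (2Z)-2-(bromomethyl)-7-(4-methoxybenzyloxy)-6-{cis-5,5-dimethyl-4-[(3Z)-3-methyl-5-(phenylsulfonyl)pent-3-en-1-yl]oxolan-2-yl}hept-2-enoate | COC(=O)/C(CBr)=C/CC[C@H](COCc1ccc(OC)cc1)[C@H]2C[C@@H](CC/C(C)=C\CS(=O)(=O)c3ccccc3)C(C)(C)O2
F2 | step 5 | 7,7-dimethyl-4-[(4,4,5,5-tetramethyl-1,3,2-dioxaborolan-2-yl)methyl]-6-oxabicyclo[3.2.1]octan-3-one (C1, C3, C4 as in 7) | O=C1[C@H](CB3OC(C)(C)C(C)(C)O3)[C@H]2C[C@@H](C1)C(C)(C)O2
F3 | step 5 | 4-(hydroxymethyl)-7,7-dimethyl-6-oxabicyclo[3.2.1]octan-3-one (C1, C3, C4 as in 7) | O=C1[C@H](CO)[C@H]2C[C@@H](C1)C(C)(C)O2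
F0 | step 2 | none | none
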